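**Retrosynthetic overview** (chroman-4-one numbering throughout; O3 is the oxygen on C3)

1. Target ⇒ (+)-aromadendrin + (E)-4-chloro-2-methylbut-2-en-1-ol, joined last by Williamson alkylation at the most acidic phenol (7-OH).
2. Ring C ⇒ disconnection of C2–C3: the flavanonol is the ring-contracted isomer of a racemic seven-membered mixed acetal (2-aryl-4H-1,3-benzodioxepin-5-one) in which C2 sits between O1 and O3. A catalytic, stereoconvergent 1,2-shift of C2 from O3 to C3 turns the seven-membered ring into the six-membered ring without gain or loss of atoms.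
3. Enabling feature: the array O1–C2H(aryl)–C3H(OH)–C4(=O) of ring C. C2 is a cation site stabilised by O1 and the para-oxygenated ring B; O3 with the C4 carbonyl is an α-ketol that can carry C2 as an acetal, acidify C3–H and chelate a metal as a Z-enediolate.
4. Acetal ⇒ α-hydroxy ketone (Rubottom oxidation of 2,4-bis(benzyloxy)-6-hydroxyacetophenone) + 4-(benzyloxy)benzaldehyde dimethyl acetal.
5. Ring order: rings A and B are bought; the temporary seven-membered acetal ring is made in step 4; ring C is formed from it in step 5.

Key step: step 5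

Assumption: the three starting materials are taken as commercial, and the ligand of step 5 is defined as the enantiomer leading to the (2R,3R) series; a small-scale trial would show the sense of induction.

**Step 1**
Reactants: 1 1-[2,4-bis(benzyloxy)-6-hydroxyphenyl]ethanone
Product: 2 {1-[2,4-bis(benzyloxy)-6-(trimethylsilyloxy)phenyl]ethenyloxy}trimethylsilane
Conditions: TMSOTf (2.3 equiv), Et3N (3 equiv), CH2Cl2, 0 °C; pentane, filtration of the salt, crude product used directly
Reagents that add atoms: trimethylsilyl triflate (TMSOTf), C[Si](C)(C)OS(=O)(=O)C(F)(F)F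
Why: Soft enolisation and silylation of a methyl ketone with a silyl triflate and an amine (silyl enol ether formation) should give the only possible enol silane and cap the chelated phenol in the same operation.

**Step 2**
Reactants: 2 {1-[2,4-bis(benzyloxy)-6-(trimethylsilyloxy)phenyl]ethenyloxy}trimethylsilane
Product: 5 1-[2,4-bis(benzyloxy)-6-hydroxyphenyl]-2-hydroxyethanone, via silyloxy oxirane 3 (not isolated), via α-silyloxy ketone 4 (not isolated)
Conditions: mCPBA (1.05 equiv), CH2Cl2, −20 to 0 °C; then 1 M HCl, THF, rt
Reagents that add atoms: 3-chloroperoxybenzoic acid (mCPBA), O=C(OO)c1cccc(Cl)c1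
Why: Rubottom oxidation: the electron-rich enol silane should be epoxidised far faster than the arene, the silyloxy oxirane 3 opens with 1,4-silyl shift to 4, and dilute acid removes both silyl groups; no stereocentre is formed.

**Step 3**
Reactants: 6 4-(benzyloxy)benzaldehyde
Product: 7 1-(benzyloxy)-4-(dimethoxymethyl)benzene
Conditions: HC(OMe)3 (3 equiv), p-TsOH·H2O (1 mol %), rt; then Et3N
Reagents that add atoms: trimethyl orthoformate, COC(OC)OC
Why: Acid-catalysed acetalisation of an electron-rich aryl aldehyde, driven to completion by the orthoester.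

**Step 4**
Reactants: 5 1-[2,4-bis(benzyloxy)-6-hydroxyphenyl]-2-hydroxyethanone; 7 1-(benzyloxy)-4-(dimethoxymethyl)benzene
Product: 8 rac-6,8-bis(benzyloxy)-2-[4-(benzyloxy)phenyl]-4H-1,3-benzodioxepin-5-one (seven-membered ring O1–C2H(aryl)–O3–CH2–C(=O) fused to ring A)
Conditions: PPTS (10 mol %), 5 Å MS, toluene (0.05 M), 50 °C; then Et3N, base-washed silica
Reagents that add atoms: none
Why: Acid-catalysed transacetalisation: the primary α-hydroxyl should exchange first and the phenol then close the seven-membered ring onto the para-alkoxybenzylic oxocarbenium ion, with methanol removed by the sieves; the acetal centre forms as a racemate, which does not matter because step 5 erases it.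

**Step 5**
Reactants: 8 rac-6,8-bis(benzyloxy)-2-[4-(benzyloxy)phenyl]-4H-1,3-benzodioxepin-5-one
Product: 10 (2R,3R)-5,7-bis(benzyloxy)-2-[4-(benzyloxy)phenyl]-3-hydroxychroman-4-one, via ring-opened enediolate oxocarbenium zwitterion 9 (not isolated)
Conditions: Sc(OTf)3 (10 mol %), Ph-pybox [2,6-bis(4-phenyl-4,5-dihydrooxazol-2-yl)pyridine] (12 mol %, premixed; ligand enantiomer chosen for the (2R,3R) product), 2,6-lutidine (20 mol %), 4 Å MS, CH2Cl2 (0.02 M), −20 °C to rt
Reagents that add atoms: none
Why: Proposed new method: Sc(OTf)3·pybox is expected to ionise the mixed acetal of 8 at the C2–O3 bond, which erases the acetal stereocentre and gives an oxocarbenium ion at C2 (stabilised by O1 and the para-benzyloxyphenyl ring B) tethered to a scandium alkoxide that chelates the C4 carbonyl; 2,6-lutidine then soft-enolises this chelate to the Z-enediolate 9, C3 adds to C2, and lutidinium protonates O3 to release 10 and the catalyst, so the step is a catalytic isomerisation (formal 1,2-shift of C2 from O3 to C3) that contracts the seven-membered ring to ring C. The closest known reaction types are the Petasis–Ferrier rearrangement and the Lewis-acid ring contraction of 1,3-dioxepine enol acetals (acetal ionisation, then enolate-to-oxocarbenium closure), the addition of chelated chiral metal enolates to oxocarbenium ions made in situ from acetals, and direct aldol reactions of metal enediolates of α-hydroxy aryl ketones. Ring C closes in a 6-(enolendo)-endo-trig mode; attack through the aryl-bearing enediolate carbon C4 would be a 5-endo-trig closure onto an oxocarbenium lying in the plane of ring A and is out of reach, and attack through oxygen only returns an acetal reversibly. C3 is set by the twofold-symmetric pybox ligand, which leaves one face of the flat five-membered scandium enediolate chelate open, and C2 is set relative to C3 by a half-chair transition state in which the E-oxocarbenium places ring B and the Z-enediolate places O3 pseudo-equatorial, giving the 2,3-trans isomer. The step needs enolisation to follow ring opening, because an enol formed inside the seven-membered ring would carry O3 cis to ring A and lead to the 2,3-cis isomer; the substrate secures this, since the ring holds O3 and the C4 carbonyl apart so that only the ring-opened α-alkoxide ketone can chelate scandium and become acidic enough for the weak base, while ionisation of the other acetal bond (C2–O1) is reversible and unproductive. Both enantiomers of racemic 8 pass through the same achiral cation, so the step is stereoconvergent.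

**Step 6**
Reactants: 10 (2R,3R)-5,7-bis(benzyloxy)-2-[4-(benzyloxy)phenyl]-3-hydroxychroman-4-one
Product: 11 (2R,3R)-3,5,7-trihydroxy-2-(4-hydroxyphenyl)chroman-4-one ((+)-aromadendrin)
Conditions: H2 (1 atm), 10 % Pd/C, EtOAc–MeOH, rt
Reagents that add atoms: none
Why: Catalytic hydrogenolysis of the three aryl benzyl ethers; the ring C2–O1 bond should be cleaved far more slowly and the ketone is not reduced at this pressure, so both stereocentres stay untouched.

**Step 7**
Reactants: 12 2-methyl-2-vinyloxirane (racemic)
Product: 13 (E)-4-chloro-2-methylbut-2-en-1-ol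
Conditions: TiCl4 (1.1 equiv), CH2Cl2, −90 to −80 °C; then 1 M HCl (aq)
Reagents that add atoms: titanium tetrachloride (TiCl4), Cl[Ti](Cl)(Cl)Cl
Why: Lewis-acid opening of the vinyl oxirane with chloride delivery at the vinyl terminus (SN2′-type 1,4-opening), a known one-step entry to this chlorohydrin; the E geometry should result from opening through the conformer that keeps the developing CH2Cl group away from the titanium-bound CH2O group.

**Step 8**
Reactants: 11 (2R,3R)-3,5,7-trihydroxy-2-(4-hydroxyphenyl)chroman-4-one; 13 (E)-4-chloro-2-methylbut-2-en-1-ol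
Product: 14 (2R,3R)-3,5-dihydroxy-7-[(E)-4-hydroxy-3-methylbut-2-enyloxy]-2-(4-hydroxyphenyl)chroman-4-one (target)
Conditions: K2CO3 (1.1 equiv), 13 (1.1 equiv), DMF (degassed), Ar, rt to 40 °C
Reagents that add atoms: none
Why: Williamson etherification: 7-OH (para to the C4 carbonyl, a vinylogous acid) is far more acidic than 4′-OH, the chelated 5-OH and the two aliphatic hydroxyls, so one equivalent of carbonate should generate only the 7-phenoxide, which displaces the primary allylic chloride by SN2 with the E geometry and both stereocentres unchanged.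

**Compound list**

1 | 1-[2,4-bis(benzyloxy)-6-hydroxyphenyl]ethanone | CC(=O)c1c(O)cc(OCc2ccccc2)cc1OCc1ccccc1 | starting material
2 | {1-[2,4-bis(benzyloxy)-6-(trimethylsilyloxy)phenyl]ethenyloxy}trimethylsilane | C=C(O[Si](C)(C)C)c1c(O[Si](C)(C)C)cc(OCc2ccccc2)cc1OCc1ccccc1 | intermediate
3 | 2-[2,4-bis(benzyloxy)-6-(trimethylsilyloxy)phenyl]-2-(trimethylsilyloxy)oxirane (racemic, not isolated) | C[Si](C)(C)OC1(CO1)c1c(O[Si](C)(C)C)cc(OCc2ccccc2)cc1OCc1ccccc1 | intermediate
4 | 1-[2,4-bis(benzyloxy)-6-(trimethylsilyloxy)phenyl]-2-(trimethylsilyloxy)ethanone (not isolated) | C[Si](C)(C)OCC(=O)c1c(O[Si](C)(C)C)cc(OCc2ccccc2)cc1OCc1ccccc1 | intermediate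
5 | 1-[2,4-bis(benzyloxy)-6-hydroxyphenyl]-2-hydroxyethanone | OCC(=O)c1c(O)cc(OCc2ccccc2)cc1OCc1ccccc1 | intermediate
6 | 4-(benzyloxy)benzaldehyde | O=Cc1ccc(OCc2ccccc2)cc1 | starting material
7 | 1-(benzyloxy)-4-(dimethoxymethyl)benzene | COC(OC)c1ccc(OCc2ccccc2)cc1 | intermediate
8 | rac-6,8-bis(benzyloxy)-2-[4-(benzyloxy)phenyl]-4H-1,3-benzodioxepin-5-one | O=C1COC(c2ccc(OCc3ccccc3)cc2)Oc2cc(OCc3ccccc3)cc(OCc3ccccc3)c21 | intermediate
9 | ring-opened Z-enediolate / E-oxocarbenium zwitterion (both enediolate oxygens on scandium in the flask; drawn metal-free with O3 as OH; not isolated) | O/C=C(\[O-])c1c(OCc2ccccc2)cc(OCc2ccccc2)cc1/[O+]=C/c1ccc(OCc2ccccc2)cc1 | intermediate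
10 | (2R,3R)-5,7-bis(benzyloxy)-2-[4-(benzyloxy)phenyl]-3-hydroxychroman-4-one | C(c1ccccc1)Oc1cc(OCc2ccccc2)c2c(c1)O[C@H](c1ccc(OCc3ccccc3)cc1)[C@@H](O)C2=O | intermediate
11 | (2R,3R)-3,5,7-trihydroxy-2-(4-hydroxyphenyl)chroman-4-one ((+)-aromadendrin) | Oc1cc(O)c2c(c1)O[C@H](c1ccc(O)cc1)[C@@H](O)C2=O | intermediate
12 | 2-methyl-2-vinyloxirane (racemic) | CC1(C=C)CO1 | starting material
13 | (E)-4-chloro-2-methylbut-2-en-1-ol | C/C(=C\CCl)CO | intermediate
14 | (2R,3R)-3,5-dihydroxy-7-[(E)-4-hydroxy-3-methylbut-2-enyloxy]-2-(4-hydroxyphenyl)chroman-4-one | C/C(=C\COc1cc(O)c2c(c1)O[C@H](c1ccc(O)cc1)[C@@H](O)C2=O)CO | target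

**Step count and risks**

Total step count: 8. Longest linear sequence: 6 (steps 1, 2, 4, 5, 6, 8); steps 3 and 7 are side branches.

Steps most likely to fail:

Step 5 (proposed new method). The chelate-directed ionisation and enolisation may not occur in the required order, unligated scandium may open a racemic background path, facial selectivity at the enediolate may be poor, or enolisation before ring opening may divert material to the 2,3-cis series. The fallback uses known chemistry and forms ring C at O1–C2 instead. It sets out from 1: protection of the phenol (MOMCl, iPr2NEt, CH2Cl2) gives the methoxymethyl ether F1. Claisen–Schmidt condensation with 6 (KOH, EtOH, rt) gives the chalcone F2. Juliá–Colonna epoxidation (poly-L-leucine, urea–H2O2, DBU, THF) gives the (αR,βS)-epoxychalcone F3. Treatment with HCl in MeOH–THF at 50 °C removes the MOM group and lets the freed phenol open the epoxide at the benzylic carbon with inversion (6-endo), while the α-carbon keeps its configuration. This returns to the route at 10.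

Step 4. Closure of the seven-membered aryl/alkyl acetal may stay incomplete, because the phenol is chelated to the ketone and open-chain or oligomeric acetals may accumulate. The fallback generates the same cation by oxidation instead of acetal exchange. It sets out from 5: O-alkylation of the phenol with 4-(benzyloxy)benzyl chloride (K2CO3, DMF, rt) gives the aryl 4-(benzyloxy)benzyl ether F4. DDQ (1.2 equiv, 4 Å MS, CH2Cl2, 0 °C to rt) then oxidises the para-alkoxybenzylic C–H to the oxocarbenium ion, which the primary α-hydroxyl traps. This returns to the route at 8.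

Step 8. Alkylation may run on to the 4′-phenol, and the base may cause epimerisation by ring opening or C-alkylation of ring A. The fallback leaves 7-OH as the only free acidic phenol. It sets out from 11: TBSCl (2.2 equiv), imidazole, DMF, 0 °C gives the 7,4′-bis-TBS ether F5. TBAF/AcOH (1 equiv, THF, −40 °C) selectively cleaves the more labile 7-O-silyl group to give the 4′-TBS ether F6. Alkylation with 13 (K2CO3, acetone, rt) gives the 7-O-alkylated 4′-TBS ether F7. Et3N·3HF in MeCN at rt then removes the silyl group and returns to the route at 14.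

**Further compounds**

F1 | step 5 | 1-[2,4-bis(benzyloxy)-6-(methoxymethoxy)phenyl]ethanone | CC(=O)c1c(OCOC)cc(OCc2ccccc2)cc1OCc1ccccc1
F2 | step 5 | (E)-1-[2,4-bis(benzyloxy)-6-(methoxymethoxy)phenyl]-3-[4-(benzyloxy)phenyl]prop-2-en-1-one | COCOc1cc(OCc2ccccc2)cc(OCc2ccccc2)c1C(=O)/C=C/c1ccc(OCc2ccccc2)cc1
F3 | step 5 | [2,4-bis(benzyloxy)-6-(methoxymethoxy)phenyl]{(2R,3S)-3-[4-(benzyloxy)phenyl]oxiran-2-yl}methanone | COCOc1cc(OCc2ccccc2)cc(OCc2ccccc2)c1C(=O)[C@@H]1O[C@H]1c1ccc(OCc2ccccc2)cc1
F4 | step 4 | 1-{2,4-bis(benzyloxy)-6-[4-(benzyloxy)benzyloxy]phenyl}-2-hydroxyethanone | OCC(=O)c1c(OCc2ccc(OCc3ccccc3)cc2)cc(OCc2ccccc2)cc1OCc1ccccc1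
F5 | step 8 | (2R,3R)-7-(tert-butyldimethylsilyloxy)-2-[4-(tert-butyldimethylsilyloxy)phenyl]-3,5-dihydroxychroman-4-one | CC(C)(C)[Si](C)(C)Oc1cc(O)c2c(c1)O[C@H](c1ccc(O[Si](C)(C)C(C)(C)C)cc1)[C@@H](O)C2=O
F6 | step 8 | (2R,3R)-2-[4-(tert-butyldimethylsilyloxy)phenyl]-3,5,7-trihydroxychroman-4-one | Oc1cc(O)c2c(c1)O[C@H](c1ccc(O[Si](C)(C)C(C)(C)C)cc1)[C@@H](O)C2=O
F7 | step 8 | (2R,3R)-2-[4-(tert-butyldimethylsilyloxy)phenyl]-3,5-dihydroxy-7-[(E)-4-hydroxy-3-methylbut-2-enyloxy]chroman-4-one | C/C(=C\COc1cc(O)c2c(c1)O[C@H](c1ccc(O[Si](C)(C)C(C)(C)C)cc1)[C@@H](O)C2=O)CO
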